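The benzene ring is made last. Its pattern is oxygen on ring C1 and C4, chain C1 attached at ring C2 beside O–C1, and methyl on ring C5 beside O–C4. This is the signature of a carbene–alkyne–CO benzannulation. One Dötz reaction between the isopropenyl(methoxy)carbene complex of Cr(CO)5 and a terminal alkyne forms ring bonds C3–C4, C2–C1 and C1–C6 and delivers the arene as a 4-methoxyphenol. The alkyne partner is the complete (S,E)-enyne. It carries the C3 stereocentre as a triethylsilyl ether (from Sharpless epoxidation of farnesol), all alkenes in place, and the C11 acid as a 2-(trimethylsilyl)ethyl ester. Buffered oxidation, reduction and one fluoride treatment finish the synthesis.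

Key step: step 13

Remark: chain atoms are numbered C1 (the CH bonded to the ring) to C15 and ring atoms C1 (CO-derived C–OH) to C6; farnesol C1–C10 become chain C1–C10; the target is 3S with E alkenes at C1=C2, C6=C7 and C10=C11; η5 and η6 ligands are written in SMILES as σ-bonded or dot-separated fragments.

Step 1
Reactants: 1 (2E,6E)-farnesol
Product: 2 (2S,3S)-2,3-epoxyfarnesol
Conditions: Ti(OiPr)4 (0.1 equiv), L-(+)-diethyl tartrate (0.12 equiv), t-BuOOH (2 equiv, anhydrous), 4 Å molecular sieves, CH2Cl2, −20 °C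
Reagents that add atoms: tert-butyl hydroperoxide, CC(C)(C)OO
Why: Sharpless asymmetric epoxidation: the allylic OH binds to titanium, so only C2=C3 is oxidised, and the L-(+)-tartrate ligand directs oxygen to the face of this E-trisubstituted allylic alcohol that gives the 2S,3S oxirane, which sets the C3–O stereocentre of the target.

Step 2
Reactants: 2 (2S,3S)-2,3-epoxyfarnesol
Product: 3 (2R,3S,6E)-1-chloro-2,3-epoxy-3,7,11-trimethyldodeca-6,10-diene
Conditions: PPh3 (1.3 equiv), CCl4, NaHCO3 (0.2 equiv), reflux
Reagents that add atoms: carbon tetrachloride, ClC(Cl)(Cl)Cl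
Why: Appel chlorination exchanges the primary OH for Cl by SN2 at C1 under essentially neutral conditions, so the acid-sensitive oxirane, its two stereocentres (C2 is now called R only because Cl changes the CIP ranking) and the two trisubstituted alkenes are left alone.

Step 3
Reactants: 3 (2R,3S,6E)-1-chloro-2,3-epoxy-3,7,11-trimethyldodeca-6,10-diene
Product: 4 (3S,6E)-3,7,11-trimethyldodeca-6,10-dien-1-yn-3-ol
Conditions: n-BuLi (3.5 equiv), THF, −78 → −20 °C; sat. aq NH4Cl
Reagents that add atoms: none
Why: Base-induced eliminative ring opening of a 2,3-epoxy chloride, a known route to propargylic alcohols: lithiation at C1 opens the oxirane by cleaving C2–O, a second elimination removes HCl, and because the C3–O bond is never touched the alcohol keeps the 3S configuration.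

Step 4
Reactants: 4 (3S,6E)-3,7,11-trimethyldodeca-6,10-dien-1-yn-3-ol
Product: 5 (3S,6E)-3,7,11-trimethyl-3-(triethylsilyloxy)dodeca-6,10-dien-1-yne
Conditions: Et3SiOTf (1.3 equiv), 2,6-lutidine (2 equiv), CH2Cl2, −78 → 0 °C
Reagents that add atoms: triethylsilyl triflate, CC[Si](CC)(CC)OS(=O)(=O)C(F)(F)F
Why: Silylation of a hindered tertiary alcohol with a silyl triflate and a non-nucleophilic base is routine, and the triethylsilyl ether is chosen because on a tertiary carbon it withstands the coming steps yet still falls to fluoride at room temperature.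

Step 5
Reactants: 5 (3S,6E)-3,7,11-trimethyl-3-(triethylsilyloxy)dodeca-6,10-dien-1-yne
Product: 7 (1E,3S,6E)-1-iodo-3,7,11-trimethyl-3-(triethylsilyloxy)dodeca-1,6,10-triene, via alkenylzirconocene chloride 6 (not isolated)
Conditions: Cp2Zr(H)Cl (1.4 equiv), THF, rt, dark; then I2 (1.4 equiv), THF, 0 °C; aq Na2S2O3
Reagents that add atoms: iodine, [I][I]; Cp2Zr(H)Cl, [H][Zr](Cl)(C1C=CC=C1)C1C=CC=C1 (Zr, Cl and cyclopentadienyl rings in 6 only, its H stays on C2)
Why: Hydrozirconation–iodinolysis: Cp2Zr(H)Cl adds syn across the terminal alkyne with zirconium on the unhindered C1, ignores trisubstituted alkenes, and the C–Zr bond is replaced by iodine with retention, which fixes the E C1=C2 alkene before any carbonyl group that the hydride could reduce is present.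

Step 6
Reactants: 7 (1E,3S,6E)-1-iodo-3,7,11-trimethyl-3-(triethylsilyloxy)dodeca-1,6,10-triene
Product: 9 (1E,3S,6E)-10,11-epoxy-1-iodo-3,7,11-trimethyl-3-(triethylsilyloxy)dodeca-1,6-diene (C10 epimers), via bromohydrin 8 (not isolated)
Conditions: NBS (1.05 equiv), THF/H2O, 0 °C; crude, then K2CO3 (2 equiv), MeOH, rt
Reagents that add atoms: water, O; N-bromosuccinimide, O=C1CCC(=O)N1Br (its Br is in 8 only)
Why: Site-selective bromohydrin formation in aqueous THF followed by Williamson-type ring closure, the classical way to epoxidise only the terminal isopropylidene unit of a polyprenyl chain: in the aqueous medium the exposed, least hindered C10=C11 alkene captures Br+, water opens the bromonium ion at the tertiary C11, and carbonate closes the oxirane, whose C10 configuration is irrelevant because C10 becomes the aldehyde carbon.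

Step 7
Reactants: 9 (1E,3S,6E)-10,11-epoxy-1-iodo-3,7,11-trimethyl-3-(triethylsilyloxy)dodeca-1,6-diene
Product: 10 (4E,8S,9E)-10-iodo-4,8-dimethyl-8-(triethylsilyloxy)deca-4,9-dienal
Conditions: H5IO6 (1.2 equiv), THF/Et2O, 0 °C, 30 min; aq NaHCO3
Reagents that add atoms: none
Why: Periodic acid hydrolyses the trisubstituted oxirane and cleaves the resulting glycol in the same pot (Malaprade-type cleavage), releasing acetone and the C10 aldehyde, while the short contact at 0 °C should spare the tertiary silyl ether, the vinyl iodide and the C6=C7 alkene.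

Step 8
Reactants: 11 2-(trimethylsilyl)ethanol; 12 (triphenylphosphoranylidene)ketene, Ph3P=C=C=O
Product: 13 2-(trimethylsilyl)ethyl (triphenylphosphoranylidene)acetate
Conditions: toluene, 90 °C, Ar
Reagents that add atoms: none
Why: Alcohols add to the ketene unit of the cumulated ylide to give the ester-stabilised phosphorane directly, a known atom-economical addition that replaces separate salt formation and deprotonation.

Step 9
Reactants: 13 2-(trimethylsilyl)ethyl (triphenylphosphoranylidene)acetate; 14 5-bromo-2-methylpent-2-ene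
Product: 16 2-(trimethylsilyl)ethyl 6-methyl-2-(triphenylphosphoranylidene)hept-5-enoate, via phosphonium bromide 15 (not isolated)
Conditions: 14 (1.5 equiv), NaI (0.2 equiv), MeCN, reflux; then CH2Cl2, 1 M aq NaOH, 0 °C
Reagents that add atoms: none
Why: C-alkylation of an ester-stabilised phosphorane with a primary halide (iodide catalysis of the SN2 step) gives the α-branched phosphonium salt, which keeps its proton because it is a weaker acid than the conjugate acid of 13, and cold aqueous NaOH then liberates ylide 16 without touching the ester.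

Step 10
Reactants: 10 (4E,8S,9E)-10-iodo-4,8-dimethyl-8-(triethylsilyloxy)deca-4,9-dienal; 16 2-(trimethylsilyl)ethyl 6-methyl-2-(triphenylphosphoranylidene)hept-5-enoate
Product: 17 2-(trimethylsilyl)ethyl (2E,6E,10S,11E)-12-iodo-6,10-dimethyl-2-(4-methylpent-3-en-1-yl)-10-(triethylsilyloxy)dodeca-2,6,11-trienoate
Conditions: 16 (1.3 equiv), toluene, 80 °C
Reagents that add atoms: none
Why: Wittig olefination with an α-branched ester-stabilised ylide reliably places the ester trans to the aldehyde-derived chain, which is the E C10=C11 geometry of the target, and the neutral ylide neither enolises the aldehyde nor disturbs the vinyl iodide.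

Step 11
Reactants: 17 vinyl iodide ester (as named in step 10); 18 ethynylmagnesium bromide
Product: 20 2-(trimethylsilyl)ethyl (2E,6E,10S,11E)-6,10-dimethyl-2-(4-methylpent-3-en-1-yl)-10-(triethylsilyloxy)tetradeca-2,6,11-trien-13-ynoate, via ethynylzinc bromide 19 (not isolated)
Conditions: 18 (0.5 M in THF, 3 equiv), ZnBr2 (3 equiv), THF, 0 °C; then 17, Pd(PPh3)4 (5 mol %), THF, rt
Reagents that add atoms: zinc dibromide, Br[Zn]Br (Zn and Br of 19 only)
Why: Negishi coupling of ethynylzinc bromide with an alkenyl iodide under zerovalent palladium catalysis gives the terminal enyne directly, with retention of the E geometry and without a silylalkyne deprotection, and the mild organozinc leaves the ester and the silyl ether alone.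

Step 12
Reactants: 21 2-bromopropene; 22 chromium hexacarbonyl, Cr(CO)6
Product: 25 pentacarbonyl[methoxy(isopropenyl)carbene]chromium, via isopropenyllithium 23 (not isolated), via lithium acylchromate 24 (not isolated)
Conditions: t-BuLi (2 equiv), Et2O, −78 °C; Cr(CO)6, Et2O, 0 °C → rt; Me3OBF4 (1.5 equiv), CH2Cl2, 0 °C
Reagents that add atoms: trimethyloxonium tetrafluoroborate, C[O+](C)C.F[B-](F)(F)F; tert-butyllithium, [Li]C(C)(C)C (Li of 23 and 24 only)
Why: Fischer carbene synthesis: isopropenyllithium from bromine–lithium exchange adds to a carbonyl ligand of Cr(CO)6 to give the lithium acylchromate, whose oxygen is methylated by the hard oxonium salt.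

Step 13
Reactants: 20 (S,E)-enyne (as named in step 11); 25 pentacarbonyl[methoxy(isopropenyl)carbene]chromium
Product: 27 2-(trimethylsilyl)ethyl (2E,6E,10S,11E)-12-(2-hydroxy-5-methoxy-4-methylphenyl)-6,10-dimethyl-2-(4-methylpent-3-en-1-yl)-10-(triethylsilyloxy)dodeca-2,6,11-trienoate, via tricarbonylchromium phenol complex 26 (not isolated)
Conditions: 25 (1.5 equiv), degassed THF (0.1 M), 50 °C, Ar; then air, MeCN/Et2O, rt; filtration through Et3N-washed SiO2
Reagents that add atoms: none
Why: On warming, 25 sheds one carbonyl ligand and binds the alkyne of 20, migratory insertion gives a chromium vinylcarbene, a CO ligand is taken up at the carbene carbon to give a metal-bound dienylketene, and ring closure followed by enolisation gives the phenol as its Cr(CO)3 complex 26, from which air removes the metal. This is the Dötz benzannulation of an alkenyl(alkoxy)carbene complex with a terminal alkyne, the carbene class for which phenol formation is most dependable, and conjugated enynes are established alkyne partners. The single ring closes by 6π electrocyclisation of the dienylketene, joining the CO-derived ring C1 to the former isopropenyl CH2 (ring C6) after the bonds alkyne CH–carbene carbon (ring C3–C4) and internal alkyne carbon–CO carbon (ring C2–C1) have been made. No stereocentre is created, and the 3S silyl ether, the E C1=C2 alkene, the three trisubstituted alkenes and the ester take no part. The selectivity required is the orientation of alkyne insertion, and the size difference between H and the alkenyl substituent puts the substituted alkyne carbon next to the CO-derived carbon, so the chain ends up ortho to the free OH and para to the methyl. The moderate temperature, the neutral medium and the silyl cap on O–C3 should keep the new ortho phenol from expelling the ionisable allylic C3–O group.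

Step 14
Reactants: 27 4-methoxyphenol (as named in step 13)
Product: 29 2-(trimethylsilyl)ethyl (2E,6E,10S,11E)-12-(2,5-dihydroxy-4-methylphenyl)-6,10-dimethyl-2-(4-methylpent-3-en-1-yl)-10-(triethylsilyloxy)dodeca-2,6,11-trienoate, via quinone 28 (not isolated)
Conditions: PhI(OAc)2 (1.1 equiv), MeCN/pH 7 buffer (NaH2PO4/Na2HPO4), 0 °C, 15 min; then aq Na2S2O4 (excess), Et2O, rt, Ar
Reagents that add atoms: water, O
Why: Oxidative demethylation of a 4-methoxyphenol with a trivalent iodine reagent in buffered aqueous acetonitrile (water adds at ring C4, methanol leaves) is a known, nearly neutral way to the para-quinone that spares the silyl ether and the ionisable C3–O bond, the quinone cannot tautomerise towards a chromenol because C3 is quaternary, and dithionite reduces it at once to the hydroquinone.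

Step 15
Reactants: 29 protected hydroquinone (as named in step 14)
Product: 30 (2E,6E,10S,11E)-12-(2,5-dihydroxy-4-methylphenyl)-10-hydroxy-6,10-dimethyl-2-(4-methylpent-3-en-1-yl)dodeca-2,6,11-trienoic acid (CNP0134639.1)
Conditions: Bu4NF (1 M in THF, 5 equiv), degassed THF, 0 °C → rt, Ar; sat. aq NH4Cl containing a little Na2S2O4
Reagents that add atoms: none
Why: Fluoride attacks both silicon atoms, cleaving the tertiary triethylsilyl ether and triggering β-elimination of ethylene and Me3SiF from the 2-(trimethylsilyl)ethyl ester, so alcohol and acid are freed together under non-acidic, oxygen-free conditions that avoid both ionisation at C3 and oxidation of the hydroquinone and leave the 3S centre untouched.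

Compound list
1 | (2E,6E)-farnesol | CC(C)=CCC/C(C)=C/CC/C(C)=C/CO | starting material
2 | (2S,3S)-2,3-epoxyfarnesol | CC(C)=CCC/C(C)=C/CC[C@]1(C)O[C@H]1CO | intermediate
3 | (2R,3S,6E)-1-chloro-2,3-epoxy-3,7,11-trimethyldodeca-6,10-diene | CC(C)=CCC/C(C)=C/CC[C@]1(C)O[C@H]1CCl | intermediate
4 | (3S,6E)-3,7,11-trimethyldodeca-6,10-dien-1-yn-3-ol | CC(C)=CCC/C(C)=C/CC[C@](C)(O)C#C | intermediate
5 | (3S,6E)-3,7,11-trimethyl-3-(triethylsilyloxy)dodeca-6,10-dien-1-yne | CC(C)=CCC/C(C)=C/CC[C@](C)(O[Si](CC)(CC)CC)C#C | intermediate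
6 | chloro[(1E,3S,6E)-3,7,11-trimethyl-3-(triethylsilyloxy)dodeca-1,6,10-trien-1-yl]zirconocene | CC(C)=CCC/C(C)=C/CC[C@](C)(O[Si](CC)(CC)CC)/C=C/[Zr](Cl)(C1C=CC=C1)C1C=CC=C1 | intermediate
7 | (1E,3S,6E)-1-iodo-3,7,11-trimethyl-3-(triethylsilyloxy)dodeca-1,6,10-triene | CC(C)=CCC/C(C)=C/CC[C@](C)(O[Si](CC)(CC)CC)/C=C/I | intermediate
8 | (6E,10S,11E)-3-bromo-12-iodo-2,6,10-trimethyl-10-(triethylsilyloxy)dodeca-6,11-dien-2-ol (epimers at the C–Br carbon) | CC(C)(O)C(Br)CC/C(C)=C/CC[C@](C)(O[Si](CC)(CC)CC)/C=C/I | intermediate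
9 | (1E,3S,6E)-10,11-epoxy-1-iodo-3,7,11-trimethyl-3-(triethylsilyloxy)dodeca-1,6-diene (C10 epimers) | CC1(C)OC1CC/C(C)=C/CC[C@](C)(O[Si](CC)(CC)CC)/C=C/I | intermediate
10 | (4E,8S,9E)-10-iodo-4,8-dimethyl-8-(triethylsilyloxy)deca-4,9-dienal | O=CCC/C(C)=C/CC[C@](C)(O[Si](CC)(CC)CC)/C=C/I | intermediate
11 | 2-(trimethylsilyl)ethanol | C[Si](C)(C)CCO | starting material
12 | (triphenylphosphoranylidene)ketene | O=C=C=P(c1ccccc1)(c1ccccc1)c1ccccc1 | starting material
13 | 2-(trimethylsilyl)ethyl (triphenylphosphoranylidene)acetate | O=C(C=P(c1ccccc1)(c1ccccc1)c1ccccc1)OCC[Si](C)(C)C | intermediate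
14 | 5-bromo-2-methylpent-2-ene | CC(C)=CCCBr | starting material
15 | {6-methyl-1-oxo-1-[2-(trimethylsilyl)ethoxy]hept-5-en-2-yl}triphenylphosphonium bromide (racemic) | [Br-].CC(C)=CCCC(C(=O)OCC[Si](C)(C)C)[P+](c1ccccc1)(c1ccccc1)c1ccccc1 | intermediate
16 | 2-(trimethylsilyl)ethyl 6-methyl-2-(triphenylphosphoranylidene)hept-5-enoate | CC(C)=CCCC(C(=O)OCC[Si](C)(C)C)=P(c1ccccc1)(c1ccccc1)c1ccccc1 | intermediate
17 | 2-(trimethylsilyl)ethyl (2E,6E,10S,11E)-12-iodo-6,10-dimethyl-2-(4-methylpent-3-en-1-yl)-10-(triethylsilyloxy)dodeca-2,6,11-trienoate | I/C=C/[C@@](C)(O[Si](CC)(CC)CC)CC/C=C(\C)CC/C=C(\CCC=C(C)C)C(=O)OCC[Si](C)(C)C | intermediate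
18 | ethynylmagnesium bromide | C#C[Mg]Br | starting material
19 | ethynylzinc bromide | C#C[Zn]Br | intermediate
20 | 2-(trimethylsilyl)ethyl (2E,6E,10S,11E)-6,10-dimethyl-2-(4-methylpent-3-en-1-yl)-10-(triethylsilyloxy)tetradeca-2,6,11-trien-13-ynoate | C#C/C=C/[C@@](C)(O[Si](CC)(CC)CC)CC/C=C(\C)CC/C=C(\CCC=C(C)C)C(=O)OCC[Si](C)(C)C | intermediate
21 | 2-bromopropene | C=C(C)Br | starting material
22 | chromium hexacarbonyl | O=C=[Cr](=C=O)(=C=O)(=C=O)(=C=O)=C=O | starting material
23 | isopropenyllithium | [Li]C(C)=C | intermediate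
24 | lithium pentacarbonyl(2-methylacryloyl)chromate | [Li+].[O-]C(C(C)=C)=[Cr](=C=O)(=C=O)(=C=O)(=C=O)=C=O | intermediate
25 | pentacarbonyl[methoxy(isopropenyl)carbene]chromium | COC(C(C)=C)=[Cr](=C=O)(=C=O)(=C=O)(=C=O)=C=O | intermediate
26 | η6-tricarbonylchromium complex of phenol 27 | COc1cc(/C=C/[C@@](C)(O[Si](CC)(CC)CC)CC/C=C(\C)CC/C=C(\CCC=C(C)C)C(=O)OCC[Si](C)(C)C)c(O)cc1C.O=C=[Cr](=C=O)=C=O | intermediate
27 | 2-(trimethylsilyl)ethyl (2E,6E,10S,11E)-12-(2-hydroxy-5-methoxy-4-methylphenyl)-6,10-dimethyl-2-(4-methylpent-3-en-1-yl)-10-(triethylsilyloxy)dodeca-2,6,11-trienoate | COc1cc(/C=C/[C@@](C)(O[Si](CC)(CC)CC)CC/C=C(\C)CC/C=C(\CCC=C(C)C)C(=O)OCC[Si](C)(C)C)c(O)cc1C | intermediate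
28 | 2-(trimethylsilyl)ethyl (2E,6E,10S,11E)-6,10-dimethyl-12-(4-methyl-3,6-dioxocyclohexa-1,4-dien-1-yl)-2-(4-methylpent-3-en-1-yl)-10-(triethylsilyloxy)dodeca-2,6,11-trienoate | CC1=CC(=O)C(/C=C/[C@@](C)(O[Si](CC)(CC)CC)CC/C=C(\C)CC/C=C(\CCC=C(C)C)C(=O)OCC[Si](C)(C)C)=CC1=O | intermediate
29 | 2-(trimethylsilyl)ethyl (2E,6E,10S,11E)-12-(2,5-dihydroxy-4-methylphenyl)-6,10-dimethyl-2-(4-methylpent-3-en-1-yl)-10-(triethylsilyloxy)dodeca-2,6,11-trienoate | Cc1cc(O)c(/C=C/[C@@](C)(O[Si](CC)(CC)CC)CC/C=C(\C)CC/C=C(\CCC=C(C)C)C(=O)OCC[Si](C)(C)C)cc1O | intermediate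
30 | (2E,6E,10S,11E)-12-(2,5-dihydroxy-4-methylphenyl)-10-hydroxy-6,10-dimethyl-2-(4-methylpent-3-en-1-yl)dodeca-2,6,11-trienoic acid | CC(C)=CCC/C(=C\CC/C(C)=C/CC[C@](C)(O)/C=C/c1cc(O)c(C)cc1O)C(=O)O | target

Total step count: 15
Longest linear sequence: 12 steps from farnesol (steps 1–7, 10, 11, 13, 14, 15)

Steps most likely to fail

Step 13. The benzannulation may be defeated by oligomerisation of the conjugated enyne at chromium, by cyclisation without CO uptake, or by thermal loss of the allylic silyloxy group under the influence of the new phenol. The fallback buys the arene instead of building it; it sets out from 17 and comes back at 30. Commercial 1-bromo-2,5-dimethoxy-4-methylbenzene is demethylated (BBr3, CH2Cl2) to 2-bromo-5-methylbenzene-1,4-diol F1. Silylation (TBSCl, imidazole, DMF) gives 1-bromo-2,5-bis(tert-butyldimethylsilyloxy)-4-methylbenzene F2. Miyaura borylation (B2pin2, Pd(dppf)Cl2, KOAc, dioxane, 80 °C) then gives the pinacol arylboronate F3. Suzuki–Miyaura coupling of F3 with 17 (Pd(dppf)Cl2, K3PO4, THF/H2O, rt) should give, with retention of the E alkene, the fully silylated hydroquinone ester F4. The fluoride treatment of step 15 would remove all four silicon groups to reach 30.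

Step 9. The neutral ylide is a weak nucleophile, so the SN2 reaction at the unactivated homoallylic bromide may be too slow and may lose to base-induced elimination of HBr. The fallback uses a phosphonate carbanion in place of the ylide; it sets out from 11 and 14 and comes back at 17. Commercial diethylphosphonoacetic acid is esterified with 11 (DCC, DMAP, CH2Cl2) to 2-(trimethylsilyl)ethyl 2-(diethoxyphosphoryl)acetate F5. Its sodium salt (NaH, DMF, NaI catalysis) is alkylated with 14 to 2-(trimethylsilyl)ethyl 2-(diethoxyphosphoryl)-6-methylhept-5-enoate F6. Horner–Wadsworth–Emmons olefination of aldehyde 10 with F6 (NaH, THF, 0 °C → rt) should give 17, and any minor alkene isomer would be removed by chromatography.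

Step 15. The hydroquinone is deprotonated by basic fluoride, so adventitious oxygen may oxidise it, and slow cleavage of the tertiary silyl ether would prolong that exposure. The fallback changes the order of unmasking so that the hydroquinone is formed last, by reduction; it sets out from 27 and comes back at 30. Bu4NF in THF acts on the air-stable monophenol 27 to give the hydroxy acid methoxyphenol F7. Buffered PhI(OAc)2 in aqueous MeCN converts it into the hydroxy acid quinone F8. Shaking with aqueous Na2S2O4 reduces F8 to 30 under neutral, reducing conditions.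

Further compounds
F1 | step 13 | 2-bromo-5-methylbenzene-1,4-diol | Cc1cc(O)c(Br)cc1O
F2 | step 13 | 1-bromo-2,5-bis(tert-butyldimethylsilyloxy)-4-methylbenzene | Cc1cc(O[Si](C)(C)C(C)(C)C)c(Br)cc1O[Si](C)(C)C(C)(C)C
F3 | step 13 | 2-[2,5-bis(tert-butyldimethylsilyloxy)-4-methylphenyl]-4,4,5,5-tetramethyl-1,3,2-dioxaborolane | Cc1cc(O[Si](C)(C)C(C)(C)C)c(B2OC(C)(C)C(C)(C)O2)cc1O[Si](C)(C)C(C)(C)C
F4 | step 13 | 2-(trimethylsilyl)ethyl (2E,6E,10S,11E)-12-[2,5-bis(tert-butyldimethylsilyloxy)-4-methylphenyl]-6,10-dimethyl-2-(4-methylpent-3-en-1-yl)-10-(triethylsilyloxy)dodeca-2,6,11-trienoate | Cc1cc(O[Si](C)(C)C(C)(C)C)c(/C=C/[C@@](C)(O[Si](CC)(CC)CC)CC/C=C(\C)CC/C=C(\CCC=C(C)C)C(=O)OCC[Si](C)(C)C)cc1O[Si](C)(C)C(C)(C)C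
F5 | step 9 | 2-(trimethylsilyl)ethyl 2-(diethoxyphosphoryl)acetate | CCOP(=O)(OCC)CC(=O)OCC[Si](C)(C)C
F6 | step 9 | 2-(trimethylsilyl)ethyl 2-(diethoxyphosphoryl)-6-methylhept-5-enoate (racemic) | CCOP(=O)(OCC)C(CCC=C(C)C)C(=O)OCC[Si](C)(C)C
F7 | step 15 | (2E,6E,10S,11E)-10-hydroxy-12-(2-hydroxy-5-methoxy-4-methylphenyl)-6,10-dimethyl-2-(4-methylpent-3-en-1-yl)dodeca-2,6,11-trienoic acid | COc1cc(/C=C/[C@@](C)(O)CC/C=C(\C)CC/C=C(\CCC=C(C)C)C(=O)O)c(O)cc1C
F8 | step 15 | (2E,6E,10S,11E)-10-hydroxy-6,10-dimethyl-12-(4-methyl-3,6-dioxocyclohexa-1,4-dien-1-yl)-2-(4-methylpent-3-en-1-yl)dodeca-2,6,11-trienoic acid | CC1=CC(=O)C(/C=C/[C@@](C)(O)CC/C=C(\C)CC/C=C(\CCC=C(C)C)C(=O)O)=CC1=O
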